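**Two settings.** If I wanted more L from a charge of Q, I had two settings to turn: the time and the charge of Z. Here Q (substrate) pairs reversibly to L, L goes on to J, and Q with the further species Z gives D, a parallel side reaction.

| flask | Q | Z | remark | time |
|---|---|---|---|---|
| Wednesday's | 16 mM | 11 mM | run made earlier |  |
| Friday's | 16 mM | 18 mM | run made earlier |  |
| flask | 16 mM | 8.00 mM |  | 15 d |

| run | time / d | L / % | Q / % |
|---|---|---|---|
| Wednesday's | 0.125 | 25.7 | 64.3 |
| Wednesday's | 0.250 | 33.9 | 44.7 |
| Wednesday's | 0.625 | 36.6 | 25.0 |
| Wednesday's | 1.67 | 17.0 | 9.4 |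
| Wednesday's | 4.00 | 3.9 | 2.6 |
| Wednesday's | 10.0 | 0 | 0.5 |
| Friday's | 0.125 | 24.8 | 61.2 |
| Friday's | 0.250 | 33.2 | 42.7 |
| Friday's | 0.625 | 32.1 | 20.5 |
| Friday's | 1.67 | 12.5 | 4.4 |
| Friday's | 4.00 | 1.4 | 0 |
| Friday's | 10.0 | 0 | 1.0 |

(each reading ± 1 percentage point)

- a species is counted by the Q in it: one L or J counts as two
- reactions considered so far: 2 Q <-> L; Q + Z -> D; L -> J

- time, not beyond 15 d, at which the flask holds most L
- the amount of L, in percent of the Q charged, at that time

**The time.** Wednesday's L fell from 36.6% at 0.625 d to 3.9% at 4.00 d, so I expected nothing from waiting until 15 d. Friday's highest L reading stood at 0.250 d and Wednesday's at 0.625 d. I placed the flask's peak between them.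

**The Z.** At 0.625 d, Friday's run, with 18 mM of Z, held 32.1% of L, less than Wednesday's 36.6% with 11 mM. That gap of 4.5 percentage points, with a scatter of 1 point on each reading, gave 0.00643 /mM. I call this share of the charge lost as L per unit of Z the Z penalty. The flask has 3.00 mM less Z than Wednesday's run, so, taking that reading as a stand-in for Wednesday's peak, I reckoned on 38.5% at the flask's peak.

**Forecast, result.** The forecast gave 39% at 0.55 d, reasoning that “the peak rises roughly 0.4 points per mM less Z”. The flask peaked at 0.466 d with 40.6%, inside my bracket and 2.1 points above my figure.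

    2 Q ⇌ L (K = 2400 /M, k = 0.0750 /M/min)
    Q + Z → D (k = 0.0590 /M/min)
    L → J (k = 5.90 × 10⁻⁴ /min)

**Penalty reused.** Without the scatter, changing the time of Wednesday's run left its peak at 38.4%, as it was, and changing its Z to the flask's gave 40.6%. For a neighbouring flask with 3.2 mM of Z, the penalty on this flask's peak gave 43.7%, and that flask reached 44.7%.

All runs were generated by integration with constants of no real substance, noise included.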